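The grey run shows the first step. With starting material in excess, its starting material stands at 55.3% at the first reading, 0.500 h, against the 52.5% that one reagent per starting material leaves, and it is still 49.4% at 8.00 h.

all flasks: reagent 0.0304 M
- violet: starting material 0.032 M; run made earlier
- amber: starting material 0.016 M; run made earlier
- grey: starting material 0.064 M; run made earlier
- winter: starting material 0.032 M; a single well-mixed tank run continuously and read at steady state, 8.0 h in it on average
- dawn: starting material 0.032 M; a closed flask charged with all of it at once and left for 8.0 h; time 8.0 h
- midnight: starting material 0.032 M; one stirred flow tank at steady state, fed with the mixture as stated, mean residence time 24.0 h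
- summer: starting material 0.032 M (fed, over 8.00 h); a stirred flask in which starting material is dosed at a steady rate over 8.00 h without added volume, worked up at 8.0 h; time 8.0 h

| run | time / h | target / % | over-reaction product / % | starting material / % |
|---|---|---|---|---|
| violet | 0.833 | 4.2 | 1.1 | 23.6 |
| violet | 1.50 | 7.0 | 0 | 18.8 |
| violet | 2.50 | 9.3 | 0 | 17.3 |
| violet | 3.00 | 8.6 | 0.5 | 14.7 |
| violet | 4.00 | 8.7 | 1.7 | 14.3 |
| violet | 5.00 | 10.0 | 0.6 | 14.7 |
| amber | 0.667 | 8.6 | 1.6 | 11.2 |
| amber | 1.00 | 14.9 | 0.5 | 6.7 |
| amber | 2.00 | 27.7 | 4.4 | 3.0 |
| amber | 3.00 | 37.7 | 4.8 | 0 |
| amber | 5.00 | 41.6 | 13.1 | 0 |
| amber | 8.00 | 44.2 | 15.2 | 0 |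
| grey | 0.500 | 0.4 | 0 | 55.3 |
| grey | 1.50 | 0.8 | 0.8 | 53.4 |
| grey | 3.00 | 0.9 | 1.8 | 53.2 |
| grey | 4.00 | 0 | 0 | 51.5 |
| grey | 6.00 | 1.7 | 0 | 52.2 |
| grey | 8.00 | 0 | 1.1 | 49.4 |

(scatter of a reading: 1 percentage point)

- percent here means starting material units held: one self-condensation product counts as two
- the stated concentrations are those of everything mixed, before any reaction; amounts are the same in each set-up
- on the list of suspects stand: starting material + reagent <-> intermediate A; intermediate A -> intermediate B; reagent + intermediate B <-> target; 2 starting material -> self-condensation product; reagent + target -> over-reaction product
- the feed brings no volume worth counting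
- the earlier runs were made in a closed, stirred flask

- the set-up with the highest share of target in all that became target or over-reaction product, at the outlet or at the end ("none" if the first two lie within 2 percentage points) (winter / dawn / midnight / summer / none)
- share of target in all that became target or over-reaction product, at the outlet or at the end, winter
- share of target in all that became target or over-reaction product, at the outlet or at the end, dawn
- share of target in all that became target or over-reaction product, at the outlet or at the end, midnight
- share of target in all that became target or over-reaction product, at the outlet or at the end, summer

So you can climb a ladder of times. First, in grey, within 0.500 h, starting material takes up one reagent. Then, over hours, target appears: amber goes from 14.9% at 1.00 h to 37.7% at 3.00 h. Target holds a second reagent, for violet's starting material stalls at 14.7%, not 5.00%, and the gap is about its target, 10.0%. Last comes over-reaction product, which takes a third reagent. Amber, with reagent to spare, reaches 15.2% at 8.00 h, while violet, where reagent is the limiting reagent at 0.950 equivalents, shows no reading above 1.7%.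

Over-reaction product needs target and free reagent together, so you should ask how long free reagent lasts. In summer, grey's uptake time of 0.500 h is short against the dose of 8.00 h, so I expect the early portions to be taken up soon after they arrive, and by plain count the reagent charge stays ahead of the delivered starting material until 7.60 h. Call this the excess window: dosing time times reagent charge over starting material charge. It counts one reagent per starting material, so reagent held in target shortens it in the flask.

Summer doses nearly all of its time inside the window, and with half its charge delivered it has amber's ratio. I therefore take amber's last share, 74.4%, for summer. Dawn, charged at once, is violet carried on, with no window at all. The last four violet readings pooled give 92.9%, which is above summer's by 18 percentage points. The tanks are fed at violet's ratio, and the window gives them no number of mine.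

The forecast names dawn as best, with winter 85%, dawn 93%, midnight 83% and summer 75%, and holds that “Dosing keeps reagent in excess early”.

The flasks give winter 88.4%, dawn 95.4%, midnight 86.5% and summer 74.0%, so the best is dawn.

    starting material + reagent ⇌ intermediate A (K = 170 M⁻¹, k = 17.0 M⁻¹ min⁻¹)
    intermediate A → intermediate B (k = 0.0380 min⁻¹)
    reagent + intermediate B ⇌ target (K = 980 M⁻¹, k = 0.410 M⁻¹ min⁻¹)
    2 starting material → self-condensation product (k = 0.00170 M⁻¹ min⁻¹)
    reagent + target → over-reaction product (k = 0.200 M⁻¹ min⁻¹)

Reagent in dawn is under a fiftieth of its charge by 2.44 h, while summer's excess window runs to 7.60 h, and summer still holds 29.0% of its reagent at 4.00 h; over-reaction product ends at 0.418% in dawn and 6.03% in summer. The neighbour of summer with 0.012 M of reagent has a window of 3.00 h, and its share is 92.7%.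

(The readings are calculated for substances that don't exist; scatter was added.)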